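1. The easy step comes first. Solid L dissolves to E, E exchanges reversibly with Q, J and X, X exchanges with D, and two E leave together as E2.

L 2.0 × 10⁻⁴ M; time 80 s

* the X standing at 80 s, as a percentage of the L charged
* the D standing at 80 s, as a percentage of the L charged

- percentages count the L that a species holds: one E2 counts as two
- for a step with 2 of a species take k times the square, and two of it per event
- solid, in amounts per volume of the solution: L
- at the start none of L is in solution
- what has only dissolved of L counts as not reacted
- run time (flask): 80 s

    2 E → E2 (k1 = 780 L mol⁻¹ s⁻¹)
    L ⇌ E, rate k2*(cs2 - [E]) while solid is left; crystals form when [E] > cs2 (cs2 = 0.025 mM, k2 = 5.9 s⁻¹)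
    E ⇌ Q (K3 = 0.16, k3 = 0.41 s⁻¹)
    E ⇌ J (K4 = 0.42, k4 = 0.62 s⁻¹)
    E ⇌ X (K5 = 0.39, k5 = 2.1 s⁻¹)
    X ⇌ D (K6 = 3.0, k6 = 0.28 s⁻¹)

2. E passes to X with a forward half-life of 0.33 s, short against 80 s, so this exchange is taken as a pre-equilibrium: [X] is 0.39 times [E]. Q and J follow E in the same way.

3. With [X] held, D fills with a time constant of 10.7 s, the equilibrium constant of X ⇌ D over its forward rate constant. That is short against the run, so [D] is 1.17 times [E]. The dissolved family E, Q, J, X and D together holds 3.14 times [E].

4. First way: let the charge dissolve whole and leave E2 aside. Then [E] is 0.0637 mM and D holds 37.3%.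

5. Second way: let solid L remain, with [E] at its solubility. The quantity to carry is the solubility share: the equilibrium constants leading from E to a species, times the solubility of E, over the charge of L. For D it is 14.6%, and for X 4.88%.

6. The two ways part, and the first cheats: its [E] stands above the solubility, where crystals form.

7. The second way must still show that solid lasts. E2 drains E at 9.75 × 10⁻⁷ M s⁻¹, which takes 39.0% of the charge over the run, and the dissolved family takes 39.2%. That leaves about 21.8% as solid. Feeding this drain holds [E] below solubility by 0.661% of it.

8. The forecast gives 4.84% for X and 14.5% for D, on the ground that “dissolution pins E just under its solubility”.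

9. The flask gives 4.84% of X and 14.5% of D at 80.0 s.

10. At that reading 23.0% of the charge still stands as solid L. In the neighbouring flask charged with 5.0 × 10⁻⁴ M of L, solid L holds 69.2% of that charge at 80.0 s, the solubility share of D comes to 5.85%, and D stands at 5.81%.

The rate constants stand for no real mixture; the rest is arithmetic.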